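**Retrosynthetic overview**

1. Last step and only ring formation: the lactone acyl–O bond of the 29-membered ring is closed by S→O acyl transfer in a 2-pyridyl thioester of the free C28 ω-hydroxy acid. This copies the ω-hydroxy-fatty-acyl thioester closure and is run on an unprotected, conformationally unbiased chain (no RCM, no protecting groups).
2. The seco acid is traced to a 2-acylcyclododecanone: retro-Claisen opening of the carbocycle gives the C1 carboxyl, and Wolff–Kishner reduction removes the C13 ketone.
3. The acylcyclododecanone is cut at C12–C13 into cyclododecanone 1 (C1–C12) and 16-hexadecanolide 2 (C13–C28; its ring oxygen ends as the 28-OH) by a crossed Claisen condensation.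
4. Ring order: the 12-membered carbocycle of 1 and the 17-membered lactone of 2 are both opened on the way; one new ring, the 29-membered lactone, is made last.

Assumption: the target has no stereocentre and no double bond, so it is a single achiral compound and needs no enantiocontrol; salts of a product that exist only until acidic work-up are not numbered separately.

**Route**

Step 1
Reactants: 1 cyclododecanone (2.5 equiv); 2 16-hexadecanolide (oxacycloheptadecan-2-one, 1.0 equiv)
Product: 4 2-(16-hydroxyhexadecanoyl)cyclododecan-1-one (racemate), via lithium cyclododec-1-en-1-olate 3 (not isolated)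
Conditions: LiN(SiMe3)2 (2.4 equiv), THF, −78 °C; then 2, −78 → 45 °C, 12 h; 1 M aq HCl, 0 °C
Reagents that add atoms: none
Why: Crossed Claisen condensation in which the preformed enolate 3 C-acylates the strain-free macrolactone 2 (it reacts as an ordinary aliphatic ester and the expelled alkoxide simply becomes the free terminal OH), driven by deprotonation of the β-diketone by the second equivalent of 3; the one new stereocentre (C2) is racemic, enolisable and destroyed in step 2.

Step 2
Reactants: 4 2-(16-hydroxyhexadecanoyl)cyclododecan-1-one
Product: 7 28-hydroxyoctacosanoic acid, via potassium 28-hydroxy-13-oxooctacosanoate 5 (not isolated), via potassium 13-hydrazinylidene-28-hydroxyoctacosanoate 6 (not isolated)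
Conditions: KOH (8 equiv), H2O, diethylene glycol, 120 °C, 2 h; then N2H4·H2O (5 equiv), 130 °C, then distil to 200 °C, 4 h; aq HCl
Reagents that add atoms: potassium hydroxide, [K+].[OH-]
Why: Retro-Claisen cleavage of the β-diketone by hydroxide at the ring carbonyl (the 12-carbon chain extension known for 2-acylcyclododecanones) turns the former cyclododecanone C=O into the C1 carboxylate, and Wolff–Kishner reduction (Huang-Minlon) in the same KOH/glycol medium then converts the isolated C13 ketone into CH2; hydrazine is added only after cleavage so that no pyrazole forms, and no stereocentre remains.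

Step 3
Reactants: 7 28-hydroxyoctacosanoic acid
Product: 9 octacosan-28-olide (octacosanolide, 1-oxacyclononacosan-2-one), via S-(pyridin-2-yl) 28-hydroxyoctacosanethioate 8 (not isolated)
Conditions: 2,2'-dipyridyl disulfide (1.5 equiv), PPh3 (1.5 equiv), toluene, 50 °C, 5 h; then syringe pump (15 h) into refluxing xylene, final 1 mM, further 10 h
Reagents that add atoms: none
Why: Corey–Nicolaou double-activation macrolactonisation, in which the 2-pyridyl thioester 8 (the pyridine nitrogen takes the hydroxyl proton) undergoes intramolecular S→O acyl transfer just as an ω-hydroxy-acyl thioester does in the thioesterase step, and the strain-free 29-membered ring closes under pseudo-high dilution; no stereocentre is formed.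

**Compound list**

1 | cyclododecanone | O=C1CCCCCCCCCCC1 | starting material
2 | 16-hexadecanolide (oxacycloheptadecan-2-one) | O=C1CCCCCCCCCCCCCCCO1 | starting material
3 | lithium cyclododec-1-en-1-olate | [Li+].[O-]C1=CCCCCCCCCCC1 | intermediate (not isolated)
4 | 2-(16-hydroxyhexadecanoyl)cyclododecan-1-one, racemic at C2 | O=C1CCCCCCCCCCC1C(=O)CCCCCCCCCCCCCCCO | intermediate
5 | potassium 28-hydroxy-13-oxooctacosanoate | [K+].[O-]C(=O)CCCCCCCCCCCC(=O)CCCCCCCCCCCCCCCO | intermediate (not isolated)
6 | potassium 13-hydrazinylidene-28-hydroxyoctacosanoate (C=N geometry undefined) | [K+].[O-]C(=O)CCCCCCCCCCCC(=NN)CCCCCCCCCCCCCCCO | intermediate (not isolated)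
7 | 28-hydroxyoctacosanoic acid | OCCCCCCCCCCCCCCCCCCCCCCCCCCCC(=O)O | intermediate
8 | S-(pyridin-2-yl) 28-hydroxyoctacosanethioate | OCCCCCCCCCCCCCCCCCCCCCCCCCCCC(=O)Sc1ccccn1 | intermediate (not isolated)
9 | octacosan-28-olide (octacosanolide), achiral | O=C1CCCCCCCCCCCCCCCCCCCCCCCCCCCO1 | target

**Step count and risks**

Total steps: 3. Longest linear sequence: 3 steps (2 → 4 → 7 → 9).

Steps most likely to fail, most risky first: step 1, step 3, step 2. They are described below in step order.

Step 1. The risk is slow C-acylation of a hindered ketone enolate by an unactivated macrolactone, with alkoxide-induced oligomerisation of 2 and incomplete conversion. The fallback replaces the reversible ester Claisen by an irreversible amide acylation; it sets out from 2 and comes back to the route at 4. Lactone 2 is opened with MeNH(OMe)·HCl and iPrMgCl (THF, −20 °C) to 16-hydroxy-N-methoxy-N-methylhexadecanamide F1. F1 is then added to enolate 3 (3.2 equiv, one equivalent is used up by the hydroxyl) in THF at −78 → 0 °C. The chelated tetrahedral adduct can neither revert nor over-react and gives 4 on acidic work-up.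

Step 2. The risk is that hydroxide attacks the exocyclic carbonyl of 4 and returns 1 plus 16-hydroxyhexadecanoate, or that incomplete cleavage leads to a pyrazole in the hydrazine stage. The fallback builds the C12–C13 bond by olefination, so no ketone has to be cleaved or removed; it sets out from 2 and comes back to the route at 7. Lactone 2 is half-reduced with iBu2AlH (CH2Cl2, −78 °C) to 16-hydroxyhexadecanal F2. Commercial 12-bromododecanoic acid (OC(=O)CCCCCCCCCCCBr) and PPh3 (MeCN, reflux) give (11-carboxyundecyl)triphenylphosphonium bromide F3. NaN(SiMe3)2 (2.1 equiv, THF, 0 °C) converts F3 into the ylide sodium 12-(triphenylphosphoranylidene)dodecanoate F4. Wittig reaction of F4 with F2 (−78 → 25 °C) gives (Z)-28-hydroxyoctacos-12-enoic acid F5, and H2 over Pd/C (EtOAc/EtOH, 50 °C) saturates it to 7.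

Step 3. The risk is that the 58-membered diolide and linear oligoesters compete with the 29-membered ring closure, and that the waxy seco acid is poorly soluble. The fallback closes the same C–O linkage from the other side, by carboxylate O-alkylation instead of acyl activation; it sets out from 7 and comes back to the route at 9. Acid 7 is heated with 48% aq HBr and H2SO4 (100 °C) to 28-bromooctacosanoic acid F6. F6 is added slowly to Cs2CO3 in DMF at 80 °C (final 2 mM). The caesium 28-bromooctacosanoate F7 formed in the flask cyclises by intramolecular SN2 displacement to 9.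

**Further compounds**

F1 | step 1 | 16-hydroxy-N-methoxy-N-methylhexadecanamide | CON(C)C(=O)CCCCCCCCCCCCCCCO
F2 | step 2 | 16-hydroxyhexadecanal | O=CCCCCCCCCCCCCCCCO
F3 | step 2 | (11-carboxyundecyl)triphenylphosphonium bromide | OC(=O)CCCCCCCCCCC[P+](c1ccccc1)(c1ccccc1)c1ccccc1.[Br-]
F4 | step 2 | sodium 12-(triphenylphosphoranylidene)dodecanoate | [Na+].[O-]C(=O)CCCCCCCCCCC=P(c1ccccc1)(c1ccccc1)c1ccccc1
F5 | step 2 | (Z)-28-hydroxyoctacos-12-enoic acid | OCCCCCCCCCCCCCCC/C=C\CCCCCCCCCCC(=O)O
F6 | step 3 | 28-bromooctacosanoic acid | OC(=O)CCCCCCCCCCCCCCCCCCCCCCCCCCCBr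
F7 | step 3 | caesium 28-bromooctacosanoate | [Cs+].[O-]C(=O)CCCCCCCCCCCCCCCCCCCCCCCCCCCBr
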